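**Assumptions (remarks on the chemistry)**
- The sense of induction of a given MandyPhos enantiomer for this doubly ortho-substituted pair is not presumed. "MandyPhos" below means the enantiomer of 1,1'-bis(diphenylphosphino)-2,2'-bis[α-(dimethylamino)benzyl]ferrocene that gives (R)-14, to be fixed in the first run by oxidising a sample of 14 to the carbinol.
- Compounds 1, 2, 9 and 12 (as a THF solution) are taken as purchased.

**Numbering used throughout**
ArB = 5-(2-methylbut-3-en-2-yl)-4-(3-methylbut-2-enyloxy)-2-(triisopropylsilyloxy)phenyl; ArA = 4-(tert-butyldimethylsilyloxy)-2-chlorophenyl.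
1 4-bromoresorcinol; 2 prenyl bromide; 3 mono-prenyl ether; 4 its triisopropylsilyl ether; 5 ortho-dienone (not isolated); 6 rearranged phenol; 7 ring B bromide; 8 ring B pinacol boronic ester; 9 4-(tert-butyldimethylsilyloxy)phenol; 10 its 2-chloro derivative; 11 ring A triflate; 12 vinylmagnesium bromide; 13 vinylboronate complex (not isolated); 14 secondary boronic ester; 15 chloromethylboronate complex (not isolated); 16 homologated primary boronic ester; 17 primary alcohol; 18 bis-silyl isoflavan; 19 Manuifolin D.

## Analysis of the target

Manuifolin D (19) is an isoflavan: a chroman (benzene ring A fused to the dihydropyran ring C) with a hydroxyl on C7 and an aryl ring B on C3. Ring B is 1,2,4,5-substituted, with a free 2'-hydroxyl, a 4'-O-prenyl ether and a 1,1-dimethylallyl group on C5'. The only stereocentre is C3 (R), a benzylic methine between the C2 and C4 methylenes. No carbonyl group or heteroatom stands next to it, so it is hard to install but cannot epimerise once set. The aryl prenyl ether ionises with acid, rearranges on heating and can be opened by low-valent metals. The terminal vinyl group rules out hydrogenation, hydroboration, ozonolysis and electrophilic halogen late in the route. The usual isoflavan tactics (reduction of an isoflavone or isoflavene, benzyl ethers, strong acid) are therefore closed, and the 2'-oxygen can compete with the ring A oxygen for C2, which would give a dihydrobenzofuran. The strategy rests on C3–C4 being a two-carbon link between C1' of ring B and C4a of ring A, with C2 a single carbon on C3: a vinyl unit can take ring B on one carbon and ring A on the other, while boron marks the position on C3 where C2 is inserted afterwards.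

## Retrosynthetic reasoning

**19 from 18.** Only the two O–Si bonds are cut in the last operation. Fluoride does this without acid, hydrogen or oxidant, so the prenyl ether and the vinyl group are not at risk. Ring A carries the tert-butyldimethylsilyl group because that phenol is bought already protected. The ring B oxygen carries the bulkier triisopropylsilyl group for three reasons: it must survive a carbonate alkylation, it shields C3' in the sigmatropic step, and in 17 it lies within reach of the C2 alkoxide, to which a smaller silyl group could migrate.

**18 from 17.** The O1–C8a bond is cut. Closing ring C by displacement at C2 with a C8a phenol would need three phenols to be told apart and would let O2' close a five-membered ring on C2. With chlorine on C8a, the C2 hydroxyl is instead arylated under palladium catalysis, and O2' and O7 stay silylated. Chlorine is chosen because it is inert in every earlier step, in particular towards a chelated palladium catalyst that has a triflate to react with.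

**17 from 16, and 16 from 14.** The C2–C3 bond is cut. C2 enters as a carbenoid carbon that inserts into the C3–B bond of 14 with retention, and the boron, now on C2, is oxidised to the hydroxyl. The gain is that C3 can be created as a C–B stereocentre, for which a catalytic enantioselective three-component reaction exists. The forward steps must leave the aryl chloride, both silyl ethers and both alkenes untouched.

**14 from 8, 12 and 11.** This is the central disconnection: C3–C1' and C4–C4a are cut together. Cutting here divides the molecule into its two aromatic rings, each available from a simple phenol, and a two-carbon unit that is bought. The forward reaction must move ring B from boron to the vinyl carbon under control of a chiral palladium catalyst and deliver ring A to the other carbon. It must insert palladium into the C–OTf bond of 11 and not into C–Cl, and it must ignore the two alkenes of ring B.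

**8 from 7, back to 1 and 2.** The C–B bond comes from the C–Br bond of 7 by palladium-catalysed borylation. The 4'-O-prenyl bond of 7 is made by alkylating phenol 6 with 2. The C5'–C bond of 6 comes from a [3,3] shift of the prenyl ether 4, which transposes the allyl unit and so gives the 1,1-dimethylallyl group directly. Compound 4 is reached from 1 by O-prenylation with 2 at the hydroxyl para to bromine (3) and silylation of the other. Bromine is carried from the start because a later bromination would have to be done in the presence of alkenes.

**11 from 10 and 9.** The triflate is made from phenol 10, and 10 from 9 by chlorination ortho to the free hydroxyl. Starting from 9 fixes which oxygen is silylated and which becomes the triflate; the two hydroxyls of a chlorohydroquinone differ too little for a clean monosilylation.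

## Alternatives that were turned down

**Alternative 1: ring A built on a lactone and aromatised last.** The disconnection removes ring A altogether: C4a–C5 and C8–C8a are cut, leading to the δ-lactone A1, which carries ring B on the carbon that becomes C3, and methyl vinyl ketone A2. In the forward step the lactone enolate adds to A2, an alkoxide base then drives the methyl ketone enolate on to the lactone carbonyl, and acid work-up closes the bicyclic vinylogous ester A3.
- For: the stereocentre sits γ to the carbonyl of A1 and cannot epimerise during the enolate chemistry; the configuration at C4a is irrelevant; no transition metal meets the prenyl ether. On this last point the alternative is stronger than the chosen route.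
- Against: ring A is an ordinary oxygenated benzene ring that can be bought, so building it costs steps. Turning A3 into the 7-hydroxychroman needs four hydrogens removed from C4a, C5 and C6, and the oxidants that do this (quinones, palladium with oxygen, halogenation and elimination) threaten the electron-rich ring B, the prenyl ether and the vinyl group. The alkoxide base endangers the aryl silyl ether. The enantioselective synthesis of A1 is still unsolved, so the stereochemical problem is only moved.
- Comparison: the chosen route keeps both aromatic rings intact from commercial phenols, needs no late change of oxidation level, and makes C3 and two C–C bonds in one catalytic step.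

**Alternative 2: cyclotrimerisation forming rings A and C.** Here C4a–C8a, C5–C6 and C7–C8 are cut, giving the 1,7-diyne A4 (a silyl alkyne and an ynol ether linked through C4, C3, C2 and O1) and ethynylboronic acid pinacol ester A5. Under ruthenium catalysis the three alkynes would combine to A6, an isoflavan with boron on C7 and silicon on C5.
- For: three bonds and two rings form in one step, which is better bond economy than the chosen key step; the C7 oxygen is placed by design as boron.
- Against: the ynol ether of A4 is sensitive to acid and water and is made with strong base on a substrate that already holds the stereocentre. The catalyst also meets a terminal vinyl group that can enter ene-yne or mixed cyclotrimerisation paths. The orientation of A5 (boron on C7 and not C6) rests only on the bulk of the silyl group. The product then needs oxidation at boron and protodesilylation at C5, the latter normally with acid that the prenyl ether does not tolerate. A4 needs its own asymmetric synthesis.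
- Comparison: counted over the whole route the alternative is longer, and it puts risk into several steps. The chosen route has one risky step with a close precedent and needs no de novo arene.

**Alternative 3: reductive decarboxylative arylation closing ring C.** The C4–C4a bond is cut, giving the N-hydroxyphthalimide ester A7 of a 3-aryl-4-aryloxybutanoic acid with bromine on C4a. At a cathode with a nickel–bipyridine catalyst the ester would lose CO2 to give the primary C4 radical, which the arylnickel formed at C4a–Br captures, and reductive elimination would give the bis-silyl ether A8.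
- For: A8 is one desilylation from 19, whereas the chosen key-step product 14 is four steps away. The O1–C8a ether is made early by simple phenol chemistry. The stereocentre of A7 could plausibly come from an asymmetric conjugate arylation of a γ-aryloxy enoate, which is at least as dependable as ligand control in a crowded conjunctive coupling. On these three points the alternative is as strong or stronger.
- Against: the radical on C4 is β to the aryl-bearing C3, so a 1,2-aryl shift and ipso attack on the ring A ether carbon are open. Intramolecular capture must outrun reduction of the radical and hydrodebromination. Zerovalent nickel with bipyridine opens allyl aryl ethers readily, so the prenyl ether is at greater risk than with palladium. A carboxyl carbon has to be built in, activated and then thrown away.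
- Comparison: the chosen route is more convergent, joining three simple pieces while the stereocentre is formed, and its closed-shell mechanism puts no radical next to C3. It pays for this with a longer endgame.

Key step: step 8

## Route

Step 1
Reactants: 1 4-bromoresorcinol (4-bromobenzene-1,3-diol); 2 prenyl bromide (1-bromo-3-methylbut-2-ene)
Product: 3 2-bromo-5-(3-methylbut-2-enyloxy)phenol
Conditions: K2CO3 (1.1 equiv), 2 (1.0 equiv), acetone, rt
Reagents that add atoms: none
Why: Williamson ether synthesis; the hydroxyl para to bromine is the less hindered and its phenoxide the more nucleophilic, so it should be alkylated preferentially, and the regioisomer and the bis-ether are removed by chromatography.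

Step 2
Reactants: 3 2-bromo-5-(3-methylbut-2-enyloxy)phenol
Product: 4 [2-bromo-5-(3-methylbut-2-enyloxy)phenoxy]triisopropylsilane
Conditions: TIPSCl, imidazole, DMF, rt to 40 °C
Reagents that add atoms: chlorotri(propan-2-yl)silane (TIPSCl), CC(C)[Si](Cl)(C(C)C)C(C)C
Why: Imidazole-mediated O-silylation of a phenol; the bulky silyl ether is chosen for its stability to carbonate bases and for the shielding it gives the neighbouring ring carbon in step 3.

Step 3
Reactants: 4 [2-bromo-5-(3-methylbut-2-enyloxy)phenoxy]triisopropylsilane
Product: 6 4-bromo-2-(2-methylbut-3-en-2-yl)-5-(triisopropylsilyloxy)phenol, via ortho-dienone 5 (not isolated)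
Conditions: PhNEt2, 190 °C (sealed tube, degassed)
Reagents that add atoms: none
Why: Aromatic Claisen rearrangement; the [3,3] shift brings the tertiary end of the prenyl group to the ortho carbon that becomes C5', the other ortho carbon (C3') being blocked by the triisopropylsilyloxy group, and dienone 5 tautomerises to phenol 6. The amine solvent keeps the medium free of acid, which should hold back ionisation of the ether and cyclisation of the product.

Step 4
Reactants: 6 4-bromo-2-(2-methylbut-3-en-2-yl)-5-(triisopropylsilyloxy)phenol; 2 prenyl bromide
Product: 7 1-bromo-5-(2-methylbut-3-en-2-yl)-4-(3-methylbut-2-enyloxy)-2-(triisopropylsilyloxy)benzene (ring B bromide)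
Conditions: K2CO3, 2, acetone, 50 °C
Reagents that add atoms: none
Why: Williamson ether synthesis at the only free phenol; the reactive allylic bromide alkylates the hindered phenoxide, and the triisopropylsilyl ether withstands K2CO3 in acetone.

Step 5
Reactants: 7 ring B bromide
Product: 8 2-[5-(2-methylbut-3-en-2-yl)-4-(3-methylbut-2-enyloxy)-2-(triisopropylsilyloxy)phenyl]-4,4,5,5-tetramethyl-1,3,2-dioxaborolane (ring B pinacol boronic ester)
Conditions: B2pin2, Pd(dppf)Cl2 (5 mol%), KOAc, 1,4-dioxane, 90 °C
Reagents that add atoms: bis(pinacolato)diboron, CC1(C)OB(OC1(C)C)B1OC(C)(C)C(C)(C)O1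
Why: Miyaura borylation of an aryl bromide; KOAc is too weak to touch the silyl ether, and the trisubstituted alkene of the prenyl ether is a poor ligand for zerovalent palladium, so ionisation of the ether should not compete.

Step 6
Reactants: 9 4-(tert-butyldimethylsilyloxy)phenol
Product: 10 4-(tert-butyldimethylsilyloxy)-2-chlorophenol
Conditions: SO2Cl2 (1.0 equiv), i-Bu2NH (10 mol%), toluene, 0 °C to rt
Reagents that add atoms: sulfuryl chloride, O=S(=O)(Cl)Cl
Why: Amine-catalysed electrophilic ortho-chlorination of a phenol; the para position is blocked and the free hydroxyl directs more strongly than the silyloxy group, so chlorine should enter next to the hydroxyl, and the first chlorine slows a second substitution.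

Step 7
Reactants: 10 4-(tert-butyldimethylsilyloxy)-2-chlorophenol
Product: 11 4-(tert-butyldimethylsilyloxy)-2-chlorophenyl trifluoromethanesulfonate (ring A triflate)
Conditions: Tf2O, pyridine, CH2Cl2, 0 °C
Reagents that add atoms: trifluoromethanesulfonic anhydride, O=S(=O)(OS(=O)(=O)C(F)(F)F)C(F)(F)F
Why: O-sulfonylation of a phenol; the only free hydroxyl reacts and the aryl silyl ether is stable to pyridine at 0 °C.

Step 8
Reactants: 8 ring B pinacol boronic ester; 12 vinylmagnesium bromide; 11 ring A triflate
Product: 14 2-{(1R)-2-[4-(tert-butyldimethylsilyloxy)-2-chlorophenyl]-1-[5-(2-methylbut-3-en-2-yl)-4-(3-methylbut-2-enyloxy)-2-(triisopropylsilyloxy)phenyl]ethyl}-4,4,5,5-tetramethyl-1,3,2-dioxaborolane, via vinylboronate complex 13 (not isolated)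
Conditions: 12 (1.0 equiv), THF, 0 °C to rt; then 11 (1.1 equiv), NaOTf (2 equiv), Pd(OAc)2 (2 mol%), MandyPhos (2.4 mol%), THF/DMSO, 60 °C
Reagents that add atoms: none
Why: Vinylmagnesium bromide adds to the boron of 8 to give the four-coordinate boronate 13. Zerovalent palladium, formed in the flask from Pd(OAc)2 and MandyPhos, inserts into the C–OTf bond of 11, a chelating bisphosphine favouring this bond over the neighbouring C–Cl bond. The cationic divalent arylpalladium binds the electron-rich vinyl group of 13 (NaOTf precipitates bromide, which would otherwise block this site) and triggers a 1,2-shift of ring B from boron to the boron-bearing carbon, anti to palladium, which forms C3–C1' and the C3 stereocentre. Reductive elimination from the resulting alkyl(aryl)palladium forms C4–C4a and returns zerovalent palladium. The closest known reaction type is the enantioselective palladium-catalysed conjunctive cross-coupling of Grignard-derived vinylboron ate complexes with aryl triflates. No ring is closed, and the configuration at C3 is controlled by the chiral ligand, which decides the alkene face that palladium occupies during the shift. The step needs triflate-over-chloride selectivity (chelating ligand), reaction at the boronate alkene only (it alone is activated by the adjacent anionic boron, the prenyl and 1,1-dimethylallyl alkenes being unactivated and hindered), and the shift in preference to direct transmetalation (favoured by the pinacol ligand on boron and the wide ferrocenyl bisphosphine).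

Step 9
Reactants: 14 secondary boronic ester
Product: 16 2-{(2R)-3-[4-(tert-butyldimethylsilyloxy)-2-chlorophenyl]-2-[5-(2-methylbut-3-en-2-yl)-4-(3-methylbut-2-enyloxy)-2-(triisopropylsilyloxy)phenyl]propyl}-4,4,5,5-tetramethyl-1,3,2-dioxaborolane, via chloromethylboronate complex 15 (not isolated)
Conditions: BrCH2Cl (2.5 equiv), n-BuLi (2.0 equiv, added last), THF, −78 °C to rt
Reagents that add atoms: chloromethyllithium, [Li]CCl, made in the flask from bromochloromethane, ClCBr, and n-butyllithium, [Li]CCCC
Why: Matteson homologation; bromine–lithium exchange on bromochloromethane is far faster than any reaction of n-butyllithium with the aryl chloride or the boronic ester, the carbenoid adds to boron to give 15, and on warming C3 migrates from boron to the CH2 carbon with loss of chloride and with retention at C3.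

Step 10
Reactants: 16 primary boronic ester
Product: 17 (2R)-3-[4-(tert-butyldimethylsilyloxy)-2-chlorophenyl]-2-[5-(2-methylbut-3-en-2-yl)-4-(3-methylbut-2-enyloxy)-2-(triisopropylsilyloxy)phenyl]propan-1-ol
Conditions: NaBO3·4H2O, THF/H2O (1:1), rt
Reagents that add atoms: sodium perborate tetrahydrate, [Na+].[O-]B1OO1.O.O.O.O
Why: Oxidation of a C–B bond by nucleophilic peroxide with 1,2-shift from boron to oxygen; perborate is mild enough to leave the aryl silyl ethers in place and does not epoxidise unactivated alkenes, and C3 is not involved.

Step 11
Reactants: 17 primary alcohol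
Product: 18 (3R)-7-(tert-butyldimethylsilyloxy)-3-[5-(2-methylbut-3-en-2-yl)-4-(3-methylbut-2-enyloxy)-2-(triisopropylsilyloxy)phenyl]chroman
Conditions: Pd(OAc)2 (5 mol%), t-BuXPhos (7.5 mol%), K3PO4, toluene, 80 °C
Reagents that add atoms: none
Why: Intramolecular Buchwald–Hartwig etherification of an aryl chloride with a primary alcohol, closing the six-membered ring C; the bulky dialkylbiarylphosphine allows insertion into C8a–Cl and makes C–O reductive elimination faster than β-hydride elimination. Both phenol oxygens are silylated, so only O1 can couple, and the sparingly soluble K3PO4 keeps the alkoxide concentration low.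

Step 12
Reactants: 18 bis-silyl isoflavan
Product: 19 Manuifolin D, (3R)-3-[2-hydroxy-5-(2-methylbut-3-en-2-yl)-4-(3-methylbut-2-enyloxy)phenyl]chroman-7-ol
Conditions: Bu4NF, AcOH, THF, 0 °C to rt
Reagents that add atoms: none
Why: Fluoride-mediated cleavage of both aryl silyl ethers; the acetic acid buffer avoids strongly basic phenoxide solutions, and nothing else in the molecule reacts with fluoride.

## Compound list

1 | 4-bromoresorcinol | Oc1ccc(Br)c(O)c1 | starting material
2 | prenyl bromide (1-bromo-3-methylbut-2-ene) | CC(C)=CCBr | starting material
3 | 2-bromo-5-(3-methylbut-2-enyloxy)phenol | Oc1cc(OCC=C(C)C)ccc1Br | intermediate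
4 | [2-bromo-5-(3-methylbut-2-enyloxy)phenoxy]triisopropylsilane | CC(C)[Si](Oc1cc(OCC=C(C)C)ccc1Br)(C(C)C)C(C)C | intermediate
5 | 4-bromo-6-(2-methylbut-3-en-2-yl)-3-(triisopropylsilyloxy)cyclohexa-2,4-dien-1-one (racemic, not isolated) | O=C1C=C(O[Si](C(C)C)(C(C)C)C(C)C)C(Br)=CC1C(C)(C)C=C | intermediate
6 | 4-bromo-2-(2-methylbut-3-en-2-yl)-5-(triisopropylsilyloxy)phenol | C=CC(C)(C)c1cc(Br)c(O[Si](C(C)C)(C(C)C)C(C)C)cc1O | intermediate
7 | 1-bromo-5-(2-methylbut-3-en-2-yl)-4-(3-methylbut-2-enyloxy)-2-(triisopropylsilyloxy)benzene | C=CC(C)(C)c1cc(Br)c(O[Si](C(C)C)(C(C)C)C(C)C)cc1OCC=C(C)C | intermediate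
8 | ring B pinacol boronic ester (ArB–Bpin) | C=CC(C)(C)c1cc(B2OC(C)(C)C(C)(C)O2)c(O[Si](C(C)C)(C(C)C)C(C)C)cc1OCC=C(C)C | intermediate
9 | 4-(tert-butyldimethylsilyloxy)phenol | Oc1ccc(O[Si](C)(C)C(C)(C)C)cc1 | starting material
10 | 4-(tert-butyldimethylsilyloxy)-2-chlorophenol | Oc1ccc(O[Si](C)(C)C(C)(C)C)cc1Cl | intermediate
11 | 4-(tert-butyldimethylsilyloxy)-2-chlorophenyl trifluoromethanesulfonate | O=S(=O)(Oc1ccc(O[Si](C)(C)C(C)(C)C)cc1Cl)C(F)(F)F | intermediate
12 | vinylmagnesium bromide | C=C[Mg]Br | starting material
13 | bromomagnesium (ArB)(vinyl)(pinacolato)borate (not isolated) | C=C[B-]1(OC(C)(C)C(C)(C)O1)c2cc(C(C)(C)C=C)c(OCC=C(C)C)cc2O[Si](C(C)C)(C(C)C)C(C)C.[Mg+]Br | intermediate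
14 | (R)-ArB–CH(Bpin)–CH2–ArA, secondary boronic ester with boron on C3 | C=CC(C)(C)c1cc([C@@H](Cc3ccc(O[Si](C)(C)C(C)(C)C)cc3Cl)B4OC(C)(C)C(C)(C)O4)c(O[Si](C(C)C)(C(C)C)C(C)C)cc1OCC=C(C)C | intermediate
15 | lithium (chloromethyl)boronate complex of 14, (R) (not isolated) | C=CC(C)(C)c1cc([C@@H](Cc3ccc(O[Si](C)(C)C(C)(C)C)cc3Cl)[B-]4(CCl)OC(C)(C)C(C)(C)O4)c(O[Si](C(C)C)(C(C)C)C(C)C)cc1OCC=C(C)C.[Li+] | intermediate
16 | (R)-ArB–CH(CH2Bpin)–CH2–ArA, primary boronic ester | C=CC(C)(C)c1cc([C@@H](Cc3ccc(O[Si](C)(C)C(C)(C)C)cc3Cl)CB4OC(C)(C)C(C)(C)O4)c(O[Si](C(C)C)(C(C)C)C(C)C)cc1OCC=C(C)C | intermediate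
17 | (2R)-3-(ArA)-2-(ArB)propan-1-ol | C=CC(C)(C)c1cc([C@@H](Cc3ccc(O[Si](C)(C)C(C)(C)C)cc3Cl)CO)c(O[Si](C(C)C)(C(C)C)C(C)C)cc1OCC=C(C)C | intermediate
18 | (3R)-7-(tert-butyldimethylsilyloxy)-3-(ArB)chroman | C=CC(C)(C)c1cc([C@@H]2COc3cc(O[Si](C)(C)C(C)(C)C)ccc3C2)c(O[Si](C(C)C)(C(C)C)C(C)C)cc1OCC=C(C)C | intermediate
19 | Manuifolin D | C=CC(C)(C)c1cc([C@@H]2COc3cc(O)ccc3C2)c(O)cc1OCC=C(C)C | target

## Step count and weak points

Total: 12 steps. Longest linear sequence: 10 steps (steps 1 to 5, then 8 to 12); the ring A branch (steps 6 and 7) is two steps.

**Step 8 (key step).** The most likely failure is that the 1,2-shift of the hindered ortho-silyloxy aryl group is slow. Direct transfer of vinyl or aryl from boron to palladium (ordinary cross-coupling) would then take over, or the two ortho substituents would erode the facial selectivity. Insertion into C–Cl and Heck-type reaction at the ring B vinyl group are less likely. The fallback gives up the boron stereocentre and sets C3 by auxiliary-controlled enolate alkylation; it sets out from bromide 7 and returns at alcohol 17.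
- Bromide 7 is coupled with the Reformatsky reagent BrZnCH2CO2Et (Pd2(dba)3, XPhos, THF) to give ethyl (ArB)acetate F1.
- LiOH hydrolysis gives (ArB)acetic acid F2.
- The mixed pivalic anhydride of F2 acylates the lithium salt of (R)-4-benzyloxazolidin-2-one to give the acyl oxazolidinone F3.
- Separately, 3-chloro-4-methylphenol F4 is silylated (TBSCl, imidazole) to its silyl ether F5, which is brominated at the methyl group (NBS, AIBN, PhCF3, reflux) to the benzylic bromide F6.
- The sodium enolate of F3 (NaN(SiMe3)2, THF, −78 °C) is alkylated by F6 on the face away from the benzyl group of the auxiliary (Evans alkylation) to give the (2R)-imide F7.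
- LiBH4 (THF, one equivalent of water, 0 °C) removes the auxiliary to give 17.

**Step 11.** The alkoxopalladium intermediate may undergo β-hydride elimination (aldehyde and hydrodechlorinated arene) instead of C–O reductive elimination, or base may strip a silyl group so that a phenoxide competes. The fallback sets out from 17 and returns at 18. The aryl chloride is borylated (Pd2(dba)3, XPhos, B2pin2, KOAc, dioxane, 100 °C) to the aryl boronic ester alcohol F8. NaBO3·4H2O oxidises it to the phenol alcohol F9, whose single free phenol is closed on to C2 by a Mitsunobu reaction (PPh3, DIAD, THF).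

**Step 3.** The product phenol may react further at 190 °C, by addition of the hydroxyl to the vinyl group (a dihydrobenzofuran) or by the abnormal Claisen pathway, and some ether may be cleaved. The fallback sets out from 4 and returns at 6. The rearrangement is run in PhNEt2 containing acetic anhydride, so that the phenol is acetylated as it forms and is isolated as the aryl acetate F10. i-Bu2AlH (CH2Cl2, −78 °C) then frees 6 without touching the silyl ether or the bromide.

**Step 1.** Alkylation may occur at the wrong hydroxyl, since the one next to bromine is the more acidic, or at both. The fallback removes the question by starting from a symmetrical diol; it sets out from 2 and returns at 6.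
- Resorcinol F11, used in excess, is mono-prenylated with 2 (K2CO3, acetone) to 3-(3-methylbut-2-enyloxy)phenol F12.
- Silylation (TIPSCl, imidazole) gives the silyl ether F13.
- The thermal [3,3] shift (PhNEt2, 190 °C) gives 2-(2-methylbut-3-en-2-yl)-5-(triisopropylsilyloxy)phenol F14.
- NBS (CH2Cl2, −78 °C) brominates the only open position para to the free hydroxyl to give 6. At this temperature ring bromination should outrun attack on the hindered vinyl group.

## Further compounds

F1 | step 8 | ethyl 2-[5-(2-methylbut-3-en-2-yl)-4-(3-methylbut-2-enyloxy)-2-(triisopropylsilyloxy)phenyl]acetate | CCOC(=O)Cc1cc(C(C)(C)C=C)c(OCC=C(C)C)cc1O[Si](C(C)C)(C(C)C)C(C)C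
F2 | step 8 | 2-[5-(2-methylbut-3-en-2-yl)-4-(3-methylbut-2-enyloxy)-2-(triisopropylsilyloxy)phenyl]acetic acid | OC(=O)Cc1cc(C(C)(C)C=C)c(OCC=C(C)C)cc1O[Si](C(C)C)(C(C)C)C(C)C
F3 | step 8 | (4R)-4-benzyl-3-[(ArB)acetyl]oxazolidin-2-one | O=C1OC[C@@H](Cc2ccccc2)N1C(=O)Cc3cc(C(C)(C)C=C)c(OCC=C(C)C)cc3O[Si](C(C)C)(C(C)C)C(C)C
F4 | step 8 | 3-chloro-4-methylphenol | Cc1ccc(O)cc1Cl
F5 | step 8 | tert-butyl(3-chloro-4-methylphenoxy)dimethylsilane | Cc1ccc(O[Si](C)(C)C(C)(C)C)cc1Cl
F6 | step 8 | [4-(bromomethyl)-3-chlorophenoxy](tert-butyl)dimethylsilane | BrCc1ccc(O[Si](C)(C)C(C)(C)C)cc1Cl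
F7 | step 8 | (4R)-4-benzyl-3-[(2R)-3-(ArA)-2-(ArB)propanoyl]oxazolidin-2-one | O=C1OC[C@@H](Cc2ccccc2)N1C(=O)[C@H](Cc3ccc(O[Si](C)(C)C(C)(C)C)cc3Cl)c4cc(C(C)(C)C=C)c(OCC=C(C)C)cc4O[Si](C(C)C)(C(C)C)C(C)C
F8 | step 11 | (2R)-3-[4-(tert-butyldimethylsilyloxy)-2-(4,4,5,5-tetramethyl-1,3,2-dioxaborolan-2-yl)phenyl]-2-(ArB)propan-1-ol | C=CC(C)(C)c1cc([C@@H](Cc3ccc(O[Si](C)(C)C(C)(C)C)cc3B4OC(C)(C)C(C)(C)O4)CO)c(O[Si](C(C)C)(C(C)C)C(C)C)cc1OCC=C(C)C
F9 | step 11 | (2R)-3-[4-(tert-butyldimethylsilyloxy)-2-hydroxyphenyl]-2-(ArB)propan-1-ol | C=CC(C)(C)c1cc([C@@H](Cc3ccc(O[Si](C)(C)C(C)(C)C)cc3O)CO)c(O[Si](C(C)C)(C(C)C)C(C)C)cc1OCC=C(C)C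
F10 | step 3 | 4-bromo-2-(2-methylbut-3-en-2-yl)-5-(triisopropylsilyloxy)phenyl acetate | C=CC(C)(C)c1cc(Br)c(O[Si](C(C)C)(C(C)C)C(C)C)cc1OC(C)=O
F11 | step 1 | resorcinol | Oc1cccc(O)c1
F12 | step 1 | 3-(3-methylbut-2-enyloxy)phenol | Oc1cccc(OCC=C(C)C)c1
F13 | step 1 | [3-(3-methylbut-2-enyloxy)phenoxy]triisopropylsilane | CC(C)[Si](Oc1cccc(OCC=C(C)C)c1)(C(C)C)C(C)C
F14 | step 1 | 2-(2-methylbut-3-en-2-yl)-5-(triisopropylsilyloxy)phenol | C=CC(C)(C)c1ccc(O[Si](C(C)C)(C(C)C)C(C)C)cc1O
A1 | alternative 1 | (5R)-5-[2-(tert-butyldimethylsilyloxy)-5-(2-methylbut-3-en-2-yl)-4-(3-methylbut-2-enyloxy)phenyl]oxan-2-one | C=CC(C)(C)c1cc([C@@H]2COC(=O)CC2)c(O[Si](C)(C)C(C)(C)C)cc1OCC=C(C)C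
A2 | alternative 1 | methyl vinyl ketone | CC(=O)C=C
A3 | alternative 1 | (3R)-3-aryl-2,3,4,4a,5,6-hexahydrochromen-7-one (either C4a epimer) | C=CC(C)(C)c1cc([C@@H]2COC3=CC(=O)CCC3C2)c(O[Si](C)(C)C(C)(C)C)cc1OCC=C(C)C
A4 | alternative 2 | (R)-2-aryl-1-(ethynyloxy)-5-(trimethylsilyl)pent-4-yne (1,7-diyne) | C=CC(C)(C)c1cc([C@@H](CC#C[Si](C)(C)C)COC#C)c(O[Si](C)(C)C(C)(C)C)cc1OCC=C(C)C
A5 | alternative 2 | ethynylboronic acid pinacol ester | C#CB1OC(C)(C)C(C)(C)O1
A6 | alternative 2 | (3R)-isoflavan with pinacolboryl on C7 and trimethylsilyl on C5 | C=CC(C)(C)c1cc([C@@H]2COc3cc(B4OC(C)(C)C(C)(C)O4)cc([Si](C)(C)C)c3C2)c(O[Si](C)(C)C(C)(C)C)cc1OCC=C(C)C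
A7 | alternative 3 | 1,3-dioxoisoindolin-2-yl (3R)-3-aryl-4-[2-bromo-5-(tert-butyldimethylsilyloxy)phenoxy]butanoate | C=CC(C)(C)c1cc([C@@H](CC(=O)ON3C(=O)c4ccccc4C3=O)COc5cc(O[Si](C)(C)C(C)(C)C)ccc5Br)c(O[Si](C)(C)C(C)(C)C)cc1OCC=C(C)C
A8 | alternative 3 | 7,2'-bis(tert-butyldimethylsilyl) ether of Manuifolin D | C=CC(C)(C)c1cc([C@@H]2COc3cc(O[Si](C)(C)C(C)(C)C)ccc3C2)c(O[Si](C)(C)C(C)(C)C)cc1OCC=C(C)C
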